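## Retrosynthetic overview

1. Target ⇒ terminal-alkene phthalide + CO + methyl vinyl ketone. The side-chain C12'–C13' bond is made by an acylzirconocene (acyl anion donor, acyl carbon from CO) adding 1,4 to the enone, at the last step on the unprotected lactone.
2. Alkene phthalide ⇒ (S)-ortho-bromo benzylic alcohol. The lactone carbon comes from CO2 after Br/Li exchange; this is the only ring closure (benzene ring bought, lactone ring closed in the third step).
3. (S)-Bromo alcohol ⇒ 2-bromo-3,5-dimethoxybenzaldehyde + di(undec-10-enyl)zinc. An amino-alcohol-catalysed enantioselective alkylation sets the single stereocentre.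
4. Bromo aldehyde ⇒ 3,5-dimethoxybenzaldehyde (regioselective bromination); zinc reagent ⇒ 11-bromoundec-1-ene.

Assumption: side-chain carbons are numbered C1' (on C3 of the phthalide) to C16' (methyl), and "cheap" is read as bulk catalogue chemicals, so the bromo aldehyde is made in step 1 rather than bought.

## Route

Step 1
Reactants: 1 3,5-dimethoxybenzaldehyde
Product: 2 2-bromo-3,5-dimethoxybenzaldehyde
Conditions: Br2 (1.05 equiv), AcOH, 0 °C to rt
Reagents that add atoms: bromine, BrBr
Why: Electrophilic aromatic bromination goes to C2 (para to one methoxy group, ortho to the other) because C4 between the two methoxy groups is more hindered, which places the halogen exactly where the lactone carbonyl carbon is needed.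

Step 2
Reactants: 2 2-bromo-3,5-dimethoxybenzaldehyde; 3 11-bromoundec-1-ene
Product: 6 (1S)-1-(2-bromo-3,5-dimethoxyphenyl)dodec-11-en-1-ol, via undec-10-enylmagnesium bromide 4 (not isolated), via di(undec-10-enyl)zinc 5 (not isolated)
Conditions: 3 (3.2 equiv), Mg, Et2O, reflux; ZnCl2 (1.6 equiv), then 1,4-dioxane, filter off the magnesium salt; then 2, (2S)-(−)-3-exo-morpholinoisoborneol (5 mol%), toluene, 0 °C; 1 M HCl
Reagents that add atoms: none
Why: Noyori-type amino-alcohol-catalysed enantioselective dialkylzinc addition, in which the zinc aminoalkoxide of the (2S)-ligand delivers the alkyl group to the Si face of the aryl aldehyde to give the (S)-carbinol (same sense as the (S)-1-phenylpropanol benchmark), the salt-free zinc reagent suppressing the racemic background.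

Step 3
Reactants: 6 (1S)-1-(2-bromo-3,5-dimethoxyphenyl)dodec-11-en-1-ol
Product: 9 (3S)-5,7-dimethoxy-3-(undec-10-en-1-yl)-2-benzofuran-1(3H)-one, via dilithiated aryl alkoxide 7 (not isolated), via hydroxy acid 8 (not isolated)
Conditions: n-BuLi (2.2 equiv), THF, −78 °C; CO2 (g), −78 °C to rt; 2 M HCl, rt
Reagents that add atoms: carbon dioxide, O=C=O
Why: O-deprotonation followed by fast bromine–lithium exchange gives the aryllithium, whose carboxylation and acid-driven 5-exo lactonisation (acyl substitution, benzylic C–O bond untouched) close the phthalide with the (S) centre retained.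

Step 4
Reactants: 9 (3S)-5,7-dimethoxy-3-(undec-10-en-1-yl)-2-benzofuran-1(3H)-one; 10 methyl vinyl ketone (but-3-en-2-one)
Product: 13 CJ-13,103, (3S)-3-(12,15-dioxohexadecyl)-5,7-dimethoxy-2-benzofuran-1(3H)-one, via alkylzirconocene chloride 11 (not isolated), via acylzirconocene chloride 12 (not isolated)
Conditions: Cp2Zr(H)Cl (1.3 equiv), CH2Cl2, rt, 45 min; CO (1 atm), rt, 2 h; then 10 (2 equiv, slow addition), Pd(OAc)2 (10 mol%), BF3·OEt2 (1 equiv), Et2O–THF 2:1, 0 °C; 1 M HCl
Reagents that add atoms: carbon monoxide, [C-]#[O+]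
Why: Schwartz hydrozirconation puts zirconium on the terminal carbon, CO migratory insertion gives an acylzirconocene chloride that behaves as an unmasked acyl anion, and its palladium-catalysed conjugate acylation (Stetter-type 1,4-addition) of the BF3-activated enone joins the acyl carbon C12' to the enone β-carbon C13' without touching the stereocentre.

## Compound list

1 | 3,5-dimethoxybenzaldehyde | COc1cc(OC)cc(C=O)c1 | starting material
2 | 2-bromo-3,5-dimethoxybenzaldehyde | COc1cc(OC)c(Br)c(C=O)c1 | intermediate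
3 | 11-bromoundec-1-ene | C=CCCCCCCCCCBr | starting material
4 | undec-10-enylmagnesium bromide | C=CCCCCCCCCC[Mg]Br | intermediate
5 | di(undec-10-enyl)zinc | C=CCCCCCCCCC[Zn]CCCCCCCCCC=C | intermediate
6 | (1S)-1-(2-bromo-3,5-dimethoxyphenyl)dodec-11-en-1-ol | COc1cc(OC)c(Br)c(c1)[C@@H](O)CCCCCCCCCC=C | intermediate
7 | lithium (1S)-1-(2-lithio-3,5-dimethoxyphenyl)dodec-11-en-1-olate | COc1cc(OC)c([Li])c(c1)[C@@H](O[Li])CCCCCCCCCC=C | intermediate
8 | 2-[(1S)-1-hydroxydodec-11-en-1-yl]-4,6-dimethoxybenzoic acid | COc1cc(OC)c(C(=O)O)c(c1)[C@@H](O)CCCCCCCCCC=C | intermediate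
9 | (3S)-5,7-dimethoxy-3-(undec-10-en-1-yl)-2-benzofuran-1(3H)-one | COc1cc(OC)c2c(c1)[C@H](CCCCCCCCCC=C)OC2=O | intermediate
10 | methyl vinyl ketone (but-3-en-2-one) | CC(=O)C=C | starting material
11 | {11-[(1S)-4,6-dimethoxy-3-oxo-1,3-dihydro-2-benzofuran-1-yl]undecyl}zirconocene chloride, Cp2Zr(Cl)R (Cp = cyclopentadienyl, drawn sigma-bonded in the SMILES) | COc1cc(OC)c2c(c1)[C@H](CCCCCCCCCCC[Zr](Cl)(C1C=CC=C1)C1C=CC=C1)OC2=O | intermediate
12 | {12-[(1S)-4,6-dimethoxy-3-oxo-1,3-dihydro-2-benzofuran-1-yl]dodecanoyl}zirconocene chloride, Cp2Zr(Cl)C(O)R (Cp drawn sigma-bonded in the SMILES) | COc1cc(OC)c2c(c1)[C@H](CCCCCCCCCCCC(=O)[Zr](Cl)(C1C=CC=C1)C1C=CC=C1)OC2=O | intermediate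
13 | CJ-13,103, (3S)-3-(12,15-dioxohexadecyl)-5,7-dimethoxy-2-benzofuran-1(3H)-one | COc1cc(OC)c2c(c1)[C@H](CCCCCCCCCCCC(=O)CCC(C)=O)OC2=O | target

## Step count

Total steps: 4. Longest linear sequence: 4 steps (1 → 2 → 6 → 9 → 13; 3 and 10 are bought and enter in steps 2 and 4).

## Steps most likely to fail, with fallbacks

Step 4 is the riskiest. Cp2Zr(H)Cl may attack the lactone before the alkene is consumed, and methyl vinyl ketone may polymerise under BF3·OEt2 or take the acyl group 1,2. The fallback sets out from 9 and comes back at 13. Linear-selective hydroformylation of 9 (Rh(acac)(CO)2 1 mol%, BiPhePhos 2 mol%, CO/H2 1:1 at 10 bar, toluene, 80 °C) gives the aldehyde 12-[(1S)-4,6-dimethoxy-3-oxo-1,3-dihydro-2-benzofuran-1-yl]dodecanal F1. A thiazolium-carbene Stetter reaction of F1 with 10 (3-benzyl-5-(2-hydroxyethyl)-4-methylthiazolium chloride 20 mol%, Et3N, EtOH, 80 °C) then gives 13. The acyl anion is then a Breslow intermediate rather than an acyl metal, and no hydride reagent meets the lactone.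

Step 2 is next. The ortho-bromo aldehyde or residual magnesium salts may erode the enantioselectivity, and only one alkyl group of 5 is transferred. The fallback sets out from 2 and comes back at 6. Grignard reagent 4 (1.2 equiv, THF, −78 °C, then 1 M HCl) adds to 2 to give racemic 1-(2-bromo-3,5-dimethoxyphenyl)dodec-11-en-1-ol F2. Dess–Martin periodinane (CH2Cl2, rt) oxidises it to the ketone 1-(2-bromo-3,5-dimethoxyphenyl)dodec-11-en-1-one F3. Corey–Bakshi–Shibata reduction of F3 with (R)-2-methyl-CBS-oxazaborolidine (20 mol%) and catecholborane (toluene, −78 °C; catecholborane rather than BH3 so that the terminal alkene is not hydroborated) gives 6. The stereocentre is then set by reagent-controlled hydride delivery (aryl as the large group) instead of by alkyl transfer.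

Step 3 is third. The hindered aryllithium may be protonated or butylated before CO2 capture. The fallback sets out from 2 and comes back at 9, so the carbonyl carbon is installed by palladium catalysis before the stereocentre exists. Methoxycarbonylation of 2 (Pd(OAc)2 3 mol%, Xantphos 6 mol%, CO 1 atm, MeOH, Na2CO3, toluene, 80 °C) gives methyl 2-formyl-4,6-dimethoxybenzoate F4. Addition of 5 to F4 under the conditions of step 2 gives the zinc alkoxide of methyl 2-[(1S)-1-hydroxydodec-11-en-1-yl]-4,6-dimethoxybenzoate F5. This closes onto the ester in the flask or on acidic work-up, with loss of methanol, to give 9.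

## Further compounds

F1 | step 4 | 12-[(1S)-4,6-dimethoxy-3-oxo-1,3-dihydro-2-benzofuran-1-yl]dodecanal | COc1cc(OC)c2c(c1)[C@H](CCCCCCCCCCCC=O)OC2=O
F2 | step 2 | racemic 1-(2-bromo-3,5-dimethoxyphenyl)dodec-11-en-1-ol | COc1cc(OC)c(Br)c(c1)C(O)CCCCCCCCCC=C
F3 | step 2 | 1-(2-bromo-3,5-dimethoxyphenyl)dodec-11-en-1-one | COc1cc(OC)c(Br)c(c1)C(=O)CCCCCCCCCC=C
F4 | step 3 | methyl 2-formyl-4,6-dimethoxybenzoate | COC(=O)c1c(OC)cc(OC)cc1C=O
F5 | step 3 | methyl 2-[(1S)-1-hydroxydodec-11-en-1-yl]-4,6-dimethoxybenzoate | COC(=O)c1c(OC)cc(OC)cc1[C@@H](O)CCCCCCCCCC=C
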